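**Retrosynthetic overview**
1. Target ⇒ C-9 esterification with (2S,3S)-epoxyangelic acid (angelic acid, Sharpless epoxidation) and final release of 8-OH from its PMB ether.
2. Ten-membered carbocycle (second ring formed) ⇒ double boron-ate 1,2-shift ring contraction of a twelve-membered cyclic bis(alkenylborate), assembled from an acyclic bis(alkenyl iodide) and ethene-derived 1,2-bis(boronate) (C-2/C-3). Both trisubstituted alkenes form with inversion of the iodide geometry.
3. γ-Lactone (first ring formed, carried through the ring contraction as a lactol silyl acetal) ⇒ zinc Barbier allylation (C-6–C-7) of (Z)-3-iodobut-2-enal with an allylic bromide.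
4. Allylic bromide ⇒ cross-metathesis of methyl 2-(bromomethyl)acrylate with the syn-diol derivative from Brown alkoxyallylboration (C-8–C-9) of (E)-3-iodo-2-methylpropenal.
5. The two iodo-enals ⇒ prop-2-yn-1-ol (Negishi carboalumination) and but-2-yn-1-ol (Red-Al/I2).

Assumption: locants C-1 to C-15 follow germacrane numbering (lactone O on C-6, C-11 on C-7); boron, silyl and PMB reagents count as reagents, every skeletal carbon comes from the numbered starting materials.

CIP labels at C-6 and C-7 change along the route because substituent priorities change (iodine on C-4, carbon or hydrogen on O-8); the spatial arrangement is that of the target throughout.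

**Step 1**
Reactants: 1 prop-2-yn-1-ol
Product: 3 (E)-3-iodo-2-methylprop-2-en-1-ol, via alkenylalane 2 (not isolated)
Conditions: AlMe3 (3 equiv), Cp2ZrCl2 (0.25 equiv), CH2Cl2, 0 °C to rt; then I2, THF, −30 to 0 °C
Reagents that add atoms: trimethylaluminium C[Al](C)C; iodine II
Why: Negishi zirconium-catalysed carboalumination adds methyl and aluminium syn across the alkyne (methyl to the internal carbon), and iodinolysis with retention gives the E iodide only.

**Step 2**
Reactants: 3 (E)-3-iodo-2-methylprop-2-en-1-ol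
Product: 4 (E)-3-iodo-2-methylprop-2-enal
Conditions: MnO2 (10 equiv), CH2Cl2, rt
Reagents that add atoms: none
Why: Neutral allylic oxidation with MnO2 leaves the alkenyl iodide and its geometry untouched.

**Step 3**
Reactants: 5 prop-2-en-1-ol
Product: 6 1-methoxy-4-[(prop-2-en-1-yloxy)methyl]benzene
Conditions: NaH, 4-MeOC6H4CH2Cl, Bu4NI (cat.), THF, 0 °C to rt
Reagents that add atoms: 4-methoxybenzyl chloride COc1ccc(CCl)cc1
Why: Williamson etherification installs the PMB group that later becomes the 8-O protecting group.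

**Step 4**
Reactants: 6 1-methoxy-4-[(prop-2-en-1-yloxy)methyl]benzene; 4 (E)-3-iodo-2-methylprop-2-enal
Product: 9 (1E,3R,4R)-1-iodo-4-[(4-methoxybenzyl)oxy]-2-methylhexa-1,5-dien-3-ol, via allyllithium 7 (not isolated), via allylborane 8 (not isolated)
Conditions: s-BuLi, THF, −78 °C; (−)-Ipc2BOMe; BF3·OEt2; then 4, −78 °C; NaOH, H2O2
Reagents that add atoms: none
Why: Brown asymmetric alkoxyallylboration: the (Z)-γ-alkoxyallylborane reacts through a chair transition state to give the syn adduct, and the isopinocampheyl groups from (+)-α-pinene direct attack to the si face of the aldehyde, which sets C-9 and C-8 as R,R.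

**Step 5**
Reactants: 9 (1E,3R,4R)-1-iodo-4-[(4-methoxybenzyl)oxy]-2-methylhexa-1,5-dien-3-ol
Product: 10 tert-butyl{[(1E,3R,4R)-1-iodo-4-[(4-methoxybenzyl)oxy]-2-methylhexa-1,5-dien-3-yl]oxy}dimethylsilane
Conditions: TBSOTf, 2,6-lutidine, CH2Cl2, −78 to 0 °C
Reagents that add atoms: tert-butyldimethylsilyl triflate CC(C)(C)[Si](C)(C)OS(=O)(=O)C(F)(F)F
Why: Silylation of the hindered allylic 9-OH gives a group that survives organozinc, hydride and organolithium steps and is orthogonal to PMB.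

**Step 6**
Reactants: 10 the silyl ether from step 5; 11 methyl 2-(bromomethyl)prop-2-enoate
Product: 12 methyl (2Z,4R,5R,6E)-2-(bromomethyl)-5-[(tert-butyldimethylsilyl)oxy]-7-iodo-4-[(4-methoxybenzyl)oxy]-6-methylhepta-2,6-dienoate
Conditions: 11 (5 equiv), second-generation Hoveyda–Grubbs catalyst RuCl2(H2IMes)(=CH-C6H4-2-OiPr) (10 mol %), CH2Cl2, 40 °C
Reagents that add atoms: none
Why: Olefin cross-metathesis engages only the monosubstituted alkene (the alkenyl iodide is inert) and gives the thermodynamic trisubstituted enoate with the chain trans to the ester, without C-8 ever being α to a carbonyl.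

**Step 7**
Reactants: 13 but-2-yn-1-ol
Product: 15 (Z)-3-iodobut-2-en-1-ol, via alkenylaluminate 14 (not isolated)
Conditions: NaAlH2(OCH2CH2OMe)2, THF, 0 °C to rt; then I2, THF, −78 °C
Reagents that add atoms: iodine II
Why: Hydroxyl-directed trans-hydroalumination places aluminium on C-3 cis to the CH2O group, and iodinolysis with retention gives the Z iodide.

**Step 8**
Reactants: 15 (Z)-3-iodobut-2-en-1-ol
Product: 16 (Z)-3-iodobut-2-enal
Conditions: MnO2, CH2Cl2, rt; used at once
Reagents that add atoms: none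
Why: MnO2 allylic oxidation under neutral conditions avoids Z to E isomerisation of the β-iodo enal.

**Step 9**
Reactants: 12 the allylic bromide from step 6; 16 (Z)-3-iodobut-2-enal
Product: 19 (4S,5R)-4-[(1R,2R,3E)-2-[(tert-butyldimethylsilyl)oxy]-4-iodo-1-[(4-methoxybenzyl)oxy]-3-methylbut-3-en-1-yl]-5-[(1Z)-2-iodoprop-1-en-1-yl]-3-methylideneoxolan-2-one, via allylzinc bromide 17 (not isolated), via hydroxy ester 18 (not isolated)
Conditions: Zn dust, THF, 0 °C; then 16, −20 °C to rt; aq. NH4Cl; PPTS (cat.), CH2Cl2, rt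
Reagents that add atoms: none
Why: Zinc Barbier (Reformatsky-type) 2-alkoxycarbonylallylation: γ-attack of the Z allylzinc through a closed chair gives the 6,7-syn adduct that lactonises to the cis-lactone, and chelation of zinc by the C-8 PMB ether makes the aldehyde add anti to the C-9 branch, which places C-11 syn to O-8 as in the target.

**Step 10**
Reactants: 19 the cis-lactone from step 9
Product: 20 the corresponding lactol (4S,5R)-…-3-methylideneoxolan-2-ol (anomer mixture)
Conditions: i-Bu2AlH (1.1 equiv), CH2Cl2, −78 °C; Rochelle salt; no acid (acid would give the 3-methylfuran)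
Reagents that add atoms: none
Why: Half-reduction of the lactone with i-Bu2AlH removes both the electrophilic carbonyl and the Michael acceptor before the organolithium step.

**Step 11**
Reactants: 20 the lactol from step 10
Product: 21 the lactol tert-butyldimethylsilyl acetal of 20 (anomer mixture)
Conditions: TBSOTf, 2,6-lutidine, CH2Cl2, −78 °C
Reagents that add atoms: tert-butyldimethylsilyl triflate CC(C)(C)[Si](C)(C)OS(=O)(=O)C(F)(F)F
Why: Silylation of the anomeric hydroxyl gives a cyclic silyl acetal that is inert to t-BuLi and keeps O-6 locked in the five-membered ring.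

**Step 12**
Reactants: 22 ethene
Product: 23 1,2-bis(4,4,5,5-tetramethyl-1,3,2-dioxaborolan-2-yl)ethane
Conditions: B2pin2, Pt(PPh3)4 (3 mol %), ethene (1 atm), toluene, 80 °C
Reagents that add atoms: bis(pinacolato)diboron CC1(C)OB(B2OC(C)(C)C(C)(C)O2)OC1(C)C
Why: Platinum-catalysed Miyaura diboration of the alkene gives the C-2/C-3 linchpin.

**Step 13**
Reactants: 21 the bis(alkenyl iodide) silyl acetal from step 11; 23 1,2-bis(4,4,5,5-tetramethyl-1,3,2-dioxaborolan-2-yl)ethane
Product: 26 (3aS,4R,5R,6Z,10E,11aS)-2,5-bis[(tert-butyldimethylsilyl)oxy]-4-[(4-methoxybenzyl)oxy]-6,10-dimethyl-3-methylidene-2,3,3a,4,5,8,9,11a-octahydrocyclodeca[b]furan, via dilithio species 24 (not isolated), via cyclic bis(borate) 25 (not isolated)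
Conditions: t-BuLi (4.2 equiv), THF–Et2O, −78 °C; 23 (1.0 equiv) added over 2 h, 2 mM, −78 to 0 °C; I2 (2.4 equiv), THF, −78 °C; NaOMe, MeOH, −78 to 0 °C
Reagents that add atoms: none
Why: Proposed new method: the dilithiated bis(alkenyl) species should capture the 1,2-bis(boronate) twice (second addition intramolecular at high dilution) to give a twelve-membered cyclic bis(alkenylborate); at each boron, iodine then triggers iodonium formation, 1,2-shift of the ring CH2 from boron to the alkenyl carbon and anti β-elimination with NaOMe, so both boron atoms leave the ring and it contracts to the ten-membered carbocycle; each event inverts the olefin geometry, so the Z 2-iodoalkene gives the 4E and the E 1-iodoalkene the 1(10)Z double bond; the closest known reactions are the intermolecular Zweifel olefination of alkenyllithium/boronic ester ate complexes and the electrophile-induced ring contraction of cyclic alkenyl boronate complexes.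

**Step 14**
Reactants: 26 the macrocyclic bis(silyl) compound from step 13
Product: 27 (3aS,4R,5R,6Z,10E,11aS)-4-[(4-methoxybenzyl)oxy]-6,10-dimethyl-3-methylidene-2,3,3a,4,5,8,9,11a-octahydrocyclodeca[b]furan-2,5-diol (anomer mixture)
Conditions: Bu4NF, THF, 0 °C
Reagents that add atoms: none
Why: Fluoride cleaves the anomeric silyl acetal and the C-9 silyl ether while the PMB ether keeps O-8 out of lactol formation.

**Step 15**
Reactants: 27 the lactol diol from step 14
Product: 28 (3aS,4R,5R,6Z,10E,11aS)-5-hydroxy-4-[(4-methoxybenzyl)oxy]-6,10-dimethyl-3-methylidene-3a,4,5,8,9,11a-hexahydrocyclodeca[b]furan-2(3H)-one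
Conditions: TEMPO (cat.), PhI(OAc)2, NaHCO3, CH2Cl2, 0 °C to rt
Reagents that add atoms: none
Why: TEMPO/PhI(OAc)2 oxidation converts the allylic lactol into the α-methylene lactone much faster than it oxidises the hindered secondary 9-OH.

**Step 16**
Reactants: 29 (Z)-2-methylbut-2-enoic acid (angelic acid)
Product: 30 (Z)-2-methylbut-2-en-1-ol
Conditions: LiAlH4, Et2O, 0 °C
Reagents that add atoms: none
Why: Hydride reduction of the acid gives the allylic alcohol with the Z geometry retained.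

**Step 17**
Reactants: 30 (Z)-2-methylbut-2-en-1-ol
Product: 31 [(2R,3S)-2,3-dimethyloxiran-2-yl]methanol
Conditions: Ti(OiPr)4, D-(−)-diethyl tartrate, t-BuOOH, 4 Å MS, CH2Cl2, −20 °C
Reagents that add atoms: tert-butyl hydroperoxide CC(C)(C)OO
Why: Sharpless asymmetric epoxidation with D-(−)-tartrate delivers oxygen to the face that gives the (2R,3S) epoxy alcohol, and the Z geometry fixes the two methyl groups trans.

**Step 18**
Reactants: 31 [(2R,3S)-2,3-dimethyloxiran-2-yl]methanol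
Product: 32 (2S,3S)-2,3-dimethyloxirane-2-carboxylic acid
Conditions: RuCl3 (cat.), NaIO4, CCl4–MeCN–H2O, rt
Reagents that add atoms: sodium periodate [Na+].[O-]I(=O)(=O)=O; water O
Why: Sharpless RuO4 oxidation takes the primary alcohol to the acid without touching the epoxide (the C-2 label changes from R to S only through priorities).

**Step 19**
Reactants: 28 the macrocyclic hydroxy lactone from step 15; 32 (2S,3S)-2,3-dimethyloxirane-2-carboxylic acid
Product: 34 (3aS,4R,5R,6Z,10E,11aS)-4-[(4-methoxybenzyl)oxy]-6,10-dimethyl-3-methylidene-2-oxo-2,3,3a,4,5,8,9,11a-octahydrocyclodeca[b]furan-5-yl (2S,3S)-2,3-dimethyloxirane-2-carboxylate, via mixed anhydride 33 (not isolated)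
Conditions: 2,4,6-Cl3C6H2COCl, Et3N, THF; then 28, DMAP, toluene, rt
Reagents that add atoms: none
Why: Yamaguchi esterification acylates the only free hydroxyl (9-OH) with retention at C-9.

**Step 20**
Reactants: 34 the PMB-protected ester from step 19
Product: 35 (3aR,4R,5R,6Z,10E,11aS)-4-hydroxy-6,10-dimethyl-3-methylidene-2-oxo-2,3,3a,4,5,8,9,11a-octahydrocyclodeca[b]furan-5-yl (2S,3S)-2,3-dimethyloxirane-2-carboxylate (target)
Conditions: DDQ, CH2Cl2–pH 7 buffer, 0 °C
Reagents that add atoms: none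
Why: Oxidative PMB cleavage under buffered, non-acidic conditions frees 8-OH last, so neither acyl migration, translactonisation nor acid-induced transannular cyclisation can intervene.

**Compound list**
1 | prop-2-yn-1-ol | C#CCO | starting material
2 | dimethylaluminium (E)-3-(dimethylalumanyl)-2-methylprop-2-en-1-olate | C/C(CO[Al](C)C)=C\[Al](C)C | intermediate
3 | (E)-3-iodo-2-methylprop-2-en-1-ol | C/C(CO)=C\I | intermediate
4 | (E)-3-iodo-2-methylprop-2-enal | C/C(C=O)=C\I | intermediate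
5 | prop-2-en-1-ol | C=CCO | starting material
6 | 1-methoxy-4-[(prop-2-en-1-yloxy)methyl]benzene | C=CCOCc1ccc(OC)cc1 | intermediate
7 | [(Z)-3-(4-methoxybenzyloxy)prop-2-en-1-yl]lithium | [Li]C/C=C\OCc1ccc(OC)cc1 | intermediate
8 | [(Z)-3-(4-methoxybenzyloxy)prop-2-en-1-yl]bis[(1R,2S,3R,5R)-2,6,6-trimethylbicyclo[3.1.1]heptan-3-yl]borane | C[C@H]1[C@H](B(C/C=C\OCc2ccc(OC)cc2)[C@@H]2C[C@@H]3C[C@H]([C@H]2C)C3(C)C)C[C@@H]2C[C@H]1C2(C)C | intermediate
9 | (1E,3R,4R)-1-iodo-4-[(4-methoxybenzyl)oxy]-2-methylhexa-1,5-dien-3-ol | I/C=C(\C)[C@@H](O)[C@H](OCc1ccc(OC)cc1)C=C | intermediate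
10 | tert-butyl{[(1E,3R,4R)-1-iodo-4-[(4-methoxybenzyl)oxy]-2-methylhexa-1,5-dien-3-yl]oxy}dimethylsilane | I/C=C(\C)[C@@H](O[Si](C)(C)C(C)(C)C)[C@H](OCc1ccc(OC)cc1)C=C | intermediate
11 | methyl 2-(bromomethyl)prop-2-enoate | C=C(CBr)C(=O)OC | starting material
12 | methyl (2Z,4R,5R,6E)-2-(bromomethyl)-5-[(tert-butyldimethylsilyl)oxy]-7-iodo-4-[(4-methoxybenzyl)oxy]-6-methylhepta-2,6-dienoate | COC(=O)/C(CBr)=C/[C@@H](OCc1ccc(OC)cc1)[C@H](O[Si](C)(C)C(C)(C)C)/C(C)=C/I | intermediate
13 | but-2-yn-1-ol | CC#CCO | starting material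
14 | sodium bis(2-methoxyethoxy)(3-methyl-2,5-dihydro-1,2-oxaluminol-2-yl)aluminate (cyclic alkenylaluminate, Al on C-3 cis to CH2O) | CC1=CCO[Al-]1(OCCOC)OCCOC.[Na+] | intermediate
15 | (Z)-3-iodobut-2-en-1-ol | C/C(I)=C/CO | intermediate
16 | (Z)-3-iodobut-2-enal | C/C(I)=C/C=O | intermediate
17 | allylzinc bromide from 12 (CH2Br replaced by CH2ZnBr, same configuration) | COC(=O)/C(C[Zn]Br)=C/[C@@H](OCc1ccc(OC)cc1)[C@H](O[Si](C)(C)C(C)(C)C)/C(C)=C/I | intermediate
18 | open 6,7-syn hydroxy ester (methyl 2-methylidene ester with 6-OH, same configuration as 19) | COC(=O)C(=C)[C@@H]([C@@H](O)/C=C(/C)I)[C@@H](OCc1ccc(OC)cc1)[C@H](O[Si](C)(C)C(C)(C)C)/C(C)=C/I | intermediate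
19 | (4S,5R)-4-[(1R,2R,3E)-2-[(tert-butyldimethylsilyl)oxy]-4-iodo-1-[(4-methoxybenzyl)oxy]-3-methylbut-3-en-1-yl]-5-[(1Z)-2-iodoprop-1-en-1-yl]-3-methylideneoxolan-2-one (cis-lactone) | C=C1C(=O)O[C@@H](/C=C(/C)I)[C@H]1[C@@H](OCc2ccc(OC)cc2)[C@H](O[Si](C)(C)C(C)(C)C)/C(C)=C/I | intermediate
20 | lactol of 19, (4S,5R)-…-3-methylideneoxolan-2-ol, C-2 epimers | C=C1C(O)O[C@@H](/C=C(/C)I)[C@H]1[C@@H](OCc2ccc(OC)cc2)[C@H](O[Si](C)(C)C(C)(C)C)/C(C)=C/I | intermediate
21 | 2-O-tert-butyldimethylsilyl acetal of 20, C-2 epimers | C=C1C(O[Si](C)(C)C(C)(C)C)O[C@@H](/C=C(/C)I)[C@H]1[C@@H](OCc2ccc(OC)cc2)[C@H](O[Si](C)(C)C(C)(C)C)/C(C)=C/I | intermediate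
22 | ethene | C=C | starting material
23 | 1,2-bis(4,4,5,5-tetramethyl-1,3,2-dioxaborolan-2-yl)ethane | CC1(C)OB(CCB2OC(C)(C)C(C)(C)O2)OC1(C)C | intermediate
24 | dilithio species from 21 (both I replaced by Li, geometry retained) | C=C1C(O[Si](C)(C)C(C)(C)C)O[C@@H](/C=C(/C)[Li])[C@H]1[C@@H](OCc2ccc(OC)cc2)[C@H](O[Si](C)(C)C(C)(C)C)/C(C)=C/[Li] | intermediate
25 | dilithium twelve-membered cyclic bis(alkenylborate) (ring C-6, C-5, C-4, B, C-3, C-2, B, C-1, C-10, C-9, C-8, C-7) | [Li+].[Li+].C=C1C(O[Si](C)(C)C(C)(C)C)O[C@H]2/C=C(/C)[B-]3(OC(C)(C)C(C)(C)O3)CC[B-]3(OC(C)(C)C(C)(C)O3)/C=C(\C)[C@@H](O[Si](C)(C)C(C)(C)C)[C@H](OCc3ccc(OC)cc3)[C@@H]12 | intermediate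
26 | (3aS,4R,5R,6Z,10E,11aS)-2,5-bis[(tert-butyldimethylsilyl)oxy]-4-[(4-methoxybenzyl)oxy]-6,10-dimethyl-3-methylidene-2,3,3a,4,5,8,9,11a-octahydrocyclodeca[b]furan, C-2 epimers | C=C1C(O[Si](C)(C)C(C)(C)C)O[C@H]2/C=C(\C)CC/C=C(/C)[C@@H](O[Si](C)(C)C(C)(C)C)[C@H](OCc3ccc(OC)cc3)[C@@H]12 | intermediate
27 | (3aS,4R,5R,6Z,10E,11aS)-4-[(4-methoxybenzyl)oxy]-6,10-dimethyl-3-methylidene-2,3,3a,4,5,8,9,11a-octahydrocyclodeca[b]furan-2,5-diol, C-2 epimers | C=C1C(O)O[C@H]2/C=C(\C)CC/C=C(/C)[C@@H](O)[C@H](OCc3ccc(OC)cc3)[C@@H]12 | intermediate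
28 | (3aS,4R,5R,6Z,10E,11aS)-5-hydroxy-4-[(4-methoxybenzyl)oxy]-6,10-dimethyl-3-methylidene-3a,4,5,8,9,11a-hexahydrocyclodeca[b]furan-2(3H)-one | C=C1C(=O)O[C@H]2/C=C(\C)CC/C=C(/C)[C@@H](O)[C@H](OCc3ccc(OC)cc3)[C@@H]12 | intermediate
29 | (Z)-2-methylbut-2-enoic acid | C/C=C(/C)C(=O)O | starting material
30 | (Z)-2-methylbut-2-en-1-ol | C/C=C(/C)CO | intermediate
31 | [(2R,3S)-2,3-dimethyloxiran-2-yl]methanol | OC[C@@]1(C)O[C@H]1C | intermediate
32 | (2S,3S)-2,3-dimethyloxirane-2-carboxylic acid | OC(=O)[C@@]1(C)O[C@H]1C | intermediate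
33 | (2S,3S)-2,3-dimethyloxirane-2-carboxylic 2,4,6-trichlorobenzoic anhydride | O=C(OC(=O)[C@@]1(C)O[C@H]1C)c1c(Cl)cc(Cl)cc1Cl | intermediate
34 | (3aS,4R,5R,6Z,10E,11aS)-4-[(4-methoxybenzyl)oxy]-6,10-dimethyl-3-methylidene-2-oxo-2,3,3a,4,5,8,9,11a-octahydrocyclodeca[b]furan-5-yl (2S,3S)-2,3-dimethyloxirane-2-carboxylate | C=C1C(=O)O[C@H]2/C=C(\C)CC/C=C(/C)[C@@H](OC(=O)[C@@]3(C)O[C@H]3C)[C@H](OCc3ccc(OC)cc3)[C@@H]12 | intermediate
35 | (3aR,4R,5R,6Z,10E,11aS)-4-hydroxy-6,10-dimethyl-3-methylidene-2-oxo-2,3,3a,4,5,8,9,11a-octahydrocyclodeca[b]furan-5-yl (2S,3S)-2,3-dimethyloxirane-2-carboxylate | C=C1C(=O)O[C@H]2/C=C(\C)CC/C=C(/C)[C@@H](OC(=O)[C@@]3(C)O[C@H]3C)[C@H](O)[C@@H]12 | target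

**Step count**
Total: 20 steps. Longest linear sequence: 13 steps (1, 2, 4, 5, 6, 9, 10, 11, 13, 14, 15, 19, 20).

**Three steps most likely to fail**

Step 13 (the proposed double boron-ate ring contraction; the second, intramolecular ate formation may lose to oligomerisation). The fallback uses known chemistry only: two ordinary intermolecular Zweifel olefinations build the open chain, and an intramolecular zinc Barbier allylation closes the ring at C-6/C-7. It sets out from 10, 15 and 23 and comes back at 28. Lithium–iodine exchange on 10 (t-BuLi, −78 °C), addition to excess 23 and I2/NaOMe give the (Z)-homoallylic boronic ester F1. Compound 15 is silylated (TBSCl, imidazole) to the silyl ether F2; its alkenyllithium is added to F1 and treated with I2/NaOMe to give the 1(10)Z,4E open-chain triene F3. Cross-metathesis of the vinyl group of F3 with 11 gives the allylic bromide F4. HF·pyridine removes the primary silyl ether to give the allylic alcohol F5, and MnO2 gives the enal F6. Zn dust in THF at 1 mM closes carbocycle and lactone together to give the macrocyclic silyl ether lactone F7, and Bu4NF then gives 28.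

Step 6 (cross-metathesis of a hindered allylic ether with a 1,1-disubstituted acrylate). The fallback sets out from 10 and comes back at 12. OsO4 (cat.)/NaIO4/2,6-lutidine cleaves the vinyl group to the α-alkoxy aldehyde F8. A Morita–Baylis–Hillman reaction with methyl acrylate (DABCO) gives the allylic alcohol F9 as a carbinol epimer mixture. NBS/Me2S then converts it, with allylic transposition, into 12.

Step 9 (face selectivity at C-7 rests on chelation by an ether oxygen, and γ-attack at a hindered carbon). The fallback sets out from 12 and comes back at 19, using hydroxyl-directed indium allylation in water. DDQ removes the PMB group to give the hydroxy bromide F10, used at once. Indium powder (In) in THF–H2O with 16 gives, through the hydroxyl-chelated allylindium, the hydroxy lactone F11. PMB trichloroacetimidate with La(OTf)3 (cat.) re-protects 8-OH to give 19.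

**Further compounds**
F1 | step 13 | 2-[(3Z,5R,6R)-5-[(tert-butyldimethylsilyl)oxy]-6-[(4-methoxybenzyl)oxy]-4-methylocta-3,7-dien-1-yl]-4,4,5,5-tetramethyl-1,3,2-dioxaborolane | C=C[C@@H](OCc1ccc(OC)cc1)[C@H](O[Si](C)(C)C(C)(C)C)/C(C)=C\CCB1OC(C)(C)C(C)(C)O1
F2 | step 13 | tert-butyl{[(2Z)-3-iodobut-2-en-1-yl]oxy}dimethylsilane | C/C(I)=C/CO[Si](C)(C)C(C)(C)C
F3 | step 13 | open-chain 1(10)Z,4E triene: C-6 primary TBS ether, 9-OTBS, 8-OPMB, terminal C-7 vinyl | C=C[C@@H](OCc1ccc(OC)cc1)[C@H](O[Si](C)(C)C(C)(C)C)/C(C)=C\CC/C(C)=C/CO[Si](C)(C)C(C)(C)C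
F4 | step 13 | methyl 2-(bromomethyl)enoate from F3 (C-7=C-11 Z, bromide on C-13) | COC(=O)/C(CBr)=C/[C@@H](OCc1ccc(OC)cc1)[C@H](O[Si](C)(C)C(C)(C)C)/C(C)=C\CC/C(C)=C/CO[Si](C)(C)C(C)(C)C
F5 | step 13 | C-6 allylic alcohol from F4 | COC(=O)/C(CBr)=C/[C@@H](OCc1ccc(OC)cc1)[C@H](O[Si](C)(C)C(C)(C)C)/C(C)=C\CC/C(C)=C/CO
F6 | step 13 | C-6 enal from F5 | COC(=O)/C(CBr)=C/[C@@H](OCc1ccc(OC)cc1)[C@H](O[Si](C)(C)C(C)(C)C)/C(C)=C\CC/C(C)=C/C=O
F7 | step 13 | (3aS,4R,5R,6Z,10E,11aS)-5-[(tert-butyldimethylsilyl)oxy]-4-[(4-methoxybenzyl)oxy]-6,10-dimethyl-3-methylidene-3a,4,5,8,9,11a-hexahydrocyclodeca[b]furan-2(3H)-one | C=C1C(=O)O[C@H]2/C=C(\C)CC/C=C(/C)[C@@H](O[Si](C)(C)C(C)(C)C)[C@H](OCc3ccc(OC)cc3)[C@@H]12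
F8 | step 6 | (2S,3R,4E)-3-[(tert-butyldimethylsilyl)oxy]-5-iodo-2-[(4-methoxybenzyl)oxy]-4-methylpent-4-enal | O=C[C@@H](OCc1ccc(OC)cc1)[C@H](O[Si](C)(C)C(C)(C)C)/C(C)=C/I
F9 | step 6 | methyl 2-methylidene-3-hydroxy ester from F8 (Morita–Baylis–Hillman adduct, carbinol epimers) | C=C(C(=O)OC)C(O)[C@@H](OCc1ccc(OC)cc1)[C@H](O[Si](C)(C)C(C)(C)C)/C(C)=C/I
F10 | step 9 | methyl (2Z,4R,5R,6E)-2-(bromomethyl)-5-[(tert-butyldimethylsilyl)oxy]-4-hydroxy-7-iodo-6-methylhepta-2,6-dienoate | COC(=O)/C(CBr)=C/[C@@H](O)[C@H](O[Si](C)(C)C(C)(C)C)/C(C)=C/I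
F11 | step 9 | cis-lactone as 19 with free 8-OH | C=C1C(=O)O[C@@H](/C=C(/C)I)[C@H]1[C@@H](O)[C@H](O[Si](C)(C)C(C)(C)C)/C(C)=C/I
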